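At early times the oak flask holds 30.0 mM of substrate against 1.20 mM of free catalyst, 25.0 substrate for each catalyst, so the catalyst must turn over many times, and the balance worth writing is that of the catalyst.

| flask | substrate | free catalyst | time |
|---|---|---|---|
| larch | 120 mM | 1.20 mM |  |
| elm | 60.0 mM | 1.20 mM |  |
| birch | 360 mM | 1.20 mM |  |
| alder | 120 mM | 3.60 mM |  |
| oak | 30.0 mM | 1.20 mM | 5.1 min |

| run | time / min | [product] / mM |
|---|---|---|
| larch run | 0.64 | 12.9 |
| larch run | 1.3 | 25.9 |
| larch run | 1.9 | 33.3 |
| larch run | 2.5 | 43.9 |
| larch run | 3.2 | 52.3 |
| larch run | 3.8 | 56.5 |
| larch run | 4.5 | 64.5 |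
| larch run | 5.1 | 67.1 |
| elm run | 0.64 | 9.3 |
| elm run | 1.3 | 15.8 |
| elm run | 1.9 | 19.8 |
| elm run | 2.5 | 25.6 |
| elm run | 3.2 | 29.4 |
| elm run | 3.8 | 33.8 |
| elm run | 4.5 | 34.5 |
| elm run | 5.1 | 35.9 |
| birch run | 0.64 | 18.8 |
| birch run | 1.3 | 38.0 |
| birch run | 1.9 | 55.8 |
| birch run | 2.5 | 71.8 |
| birch run | 3.2 | 87.7 |
| birch run | 3.8 | 102.7 |
| birch run | 4.5 | 119.1 |
| birch run | 5.1 | 130.1 |
| alder run | 0.64 | 28.8 |
| alder run | 1.3 | 53.5 |
| alder run | 1.9 | 68.5 |
| alder run | 2.5 | 80.3 |
| alder run | 3.2 | 91.7 |
| alder run | 3.8 | 97.9 |
| alder run | 4.5 | 102.5 |
| alder run | 5.1 | 106.4 |

(readings scatter by 1 mM)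

- Overall: substrate -> product, with free catalyst as catalyst.
- Constant volume, constant temperature.
- Readings of a species count what is bound in complexes too.
- An order is taken over about fifteen percent of the charge, up and down.

- order of the initial rate in [substrate], near the charge of the larch run, the rate being that where two percent of its substrate are product (one fixed amount of product, the same in the runs compared)
- order of the initial rate in [free catalyst], near the charge of the larch run, the rate being that where two percent of its substrate are product
- the elm run starts with 60.0 mM less of substrate than the larch run, and with no product. Compared where both hold the same amount of substrate, once fifteen percent of what the elm run was charged with has turned into product, is the elm run faster, slower or alike (within a tenth)?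
- product in the oak run at 5.1 min, as a share of the substrate charged

That balance can be read through the dose D. At 5.1 min the elm run stands at D = 0.912, the natural logarithm of substrate charged, S₀, over substrate left, S₀ − P, with P the product:

D = ln(S₀ / (S₀ − P))

For a pseudo-first-order rate in substrate, the slope of D would be a constant times the catalyst still at work, with substrate loss divided out.

The elm run shows what the oak run should do, stage by stage. In the first instants D climbs at 0.263 min⁻¹. In the middle, up to 2.5 min, it climbs at 0.209 min⁻¹. At the end, from 2.5 min to 5.1 min, the readings give 0.137 min⁻¹, about half of its first value. Over the first and the last of these windows the birch run, with more substrate, holds steady, 0.0838 min⁻¹ and then 0.0869 min⁻¹. So catalyst appears to drop out of work where substrate is thin, and the oak run has the thinnest substrate of these runs.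

At 5.1 min the larch run has D = 0.819, lower than the elm run. My reckoning gives the oak run, a further halving of the charge, the same step again:

D(oak) = 0.912 + (0.912 − 0.819) = 1.01

share = 1 − exp(−D) = 63.4%

One reading's scatter moves the elm dose by 0.0415, so this share is good to a few points. It leaves 10.9 mM of substrate at 5.1 min.

The forecast gives 0.4 and 0.8 for the orders, faster for the elm run, and 62% for the oak run, a little lower than the share reckoned here. Its ground for the slowing is this: “something builds up or the catalyst is lost”.

The flask gives 0.52 and 0.82 for the orders, and the elm run is faster, with a rate ratio of 1.9. The oak run reaches 65.2%, more than the share reckoned here and more than the forecast. The forecast parts from the flask on the substrate order, 0.4 against 0.52.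

    free catalyst + substrate ⇌ catalyst-substrate complex, settled at all times (39.40 M⁻¹)
    catalyst-substrate complex → product + free catalyst (29.94 min⁻¹)
    free catalyst → spent catalyst (1.050 min⁻¹)
    2 free catalyst ⇌ resting dimer, settled at all times (5360 M⁻¹)

In the oak run the catalyst-substrate complex began at 1.18 complex per free catalyst and gave product, while free catalyst turned to spent catalyst with a life of 0.952 min; at 5.1 min the dose stood at 1.06, which is 0.148 above the dose read in the elm run, with 10.4 mM of substrate left. The birch run began at 14.2 complex per free catalyst, and its dose grew at 0.0893 min⁻¹ up to 3.22 min and at 0.0850 min⁻¹ from there to 7.99 min.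

The earlier runs and the new flask are simulated from invented constants, noise included.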